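**Strategy.** The 2H-pyran ring (O1, C2, C3, C4, C4a, C8a) is grown from the 2,5-dihydrofuran ring of a 1-oxaspiro[4.5]deca-3,6,9-trien-8-one. The feature exploited is the para relation between O1 on C8a and the hydroxyl on C6, which marks the arene as a rearranged para-quinol ether. A Lewis-acid dienone–phenol rearrangement moves alkenyl carbon C4 from the spiro carbon (later C8a) to its neighbour (later C4a). This one isomerisation forms C4–C4a, enlarges the ring from five to six members and unveils the phenol, while no bond at C2 is touched. C2 stems from a Sharpless epoxidation; the side chain is joined by Suzuki coupling.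

Key step: step 9

Remark: the labels O1, C2, C3, C4, C4a, C6 and C8a follow the chromene numbering of the target and are kept for the same atoms in all precursors. Compounds 1, 6 and 11 are taken as catalogue chemicals.

**Fragment A (side chain)**

Step 1
Reactants: 1 dihydro-β-ionone
Product: 3 2-(but-3-yn-1-yl)-1,3,3-trimethylcyclohex-1-ene, via enol phosphate 2 (not isolated)
Conditions: LiN(iPr)2 (1.05 equiv), THF, −78 °C; ClP(O)(OEt)2 (1.1 equiv), −78 °C to rt; then LiN(iPr)2 (2.3 equiv), THF, −78 °C to rt; H2O
Reagents that add atoms: diethyl chlorophosphate, CCOP(=O)(Cl)OCC (its atoms stand only in intermediate 2)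
Why: Kinetic deprotonation at the methyl group, O-phosphorylation and base-induced elimination of diethyl phosphate is the Negishi conversion of a methyl ketone into a terminal alkyne, and the tetrasubstituted ring alkene is inert to the amide base.

Step 2
Reactants: 3 2-(but-3-yn-1-yl)-1,3,3-trimethylcyclohex-1-ene
Product: 5 2-[(3E)-4-iodo-3-methylbut-3-en-1-yl]-1,3,3-trimethylcyclohex-1-ene, via alkenylalane 4 (not isolated)
Conditions: AlMe3 (2 equiv), Cp2ZrCl2 (0.25 equiv), CH2Cl2, 0 °C to rt; then I2, THF, −30 to 0 °C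
Reagents that add atoms: trimethylaluminium, C[Al](C)C; iodine, II
Why: The Negishi zirconium-catalysed carboalumination adds methyl and aluminium syn across the terminal alkyne with aluminium at the terminus, and iodinolysis with retention should fix the E trisubstituted alkene of the side chain.

**Fragment B (stereocentre and arene)**

Step 3
Reactants: 6 (E)-3-methylpent-2-en-4-yn-1-ol
Product: 8 [(2R,3R)-3-ethynyl-3-methyloxiran-2-yl]methyl 4-toluenesulfonate, via epoxy alcohol 7 (not isolated)
Conditions: Ti(OiPr)4 (10 mol %), D-(−)-diisopropyl tartrate (13 mol %), t-BuOOH (2 equiv), 4 Å molecular sieves, CH2Cl2, −20 °C; P(OMe)3; then TsCl, Et3N, DMAP (cat.), −10 °C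
Reagents that add atoms: tert-butyl hydroperoxide, CC(C)(C)OO; 4-toluenesulfonyl chloride, Cc1ccc(cc1)S(=O)(=O)Cl
Why: In the Katsuki–Sharpless asymmetric epoxidation the D-(−)-tartrate should convert an E-3,3-disubstituted allylic alcohol into the (2R,3R)-epoxide, which sets the later C2–O1 bond and its configuration by reagent control, and tosylation in the same flask avoids isolating the small water-soluble epoxy alcohol.

Step 4
Reactants: 8 [(2R,3R)-3-ethynyl-3-methyloxiran-2-yl]methyl 4-toluenesulfonate
Product: 10 (3S)-3-methylpent-1-en-4-yn-3-ol, via epoxy iodide 9 (not isolated)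
Conditions: NaI (3 equiv), Zn dust (4 equiv), EtOH, 60 °C; product kept as a concentrated ether solution because of its volatility
Reagents that add atoms: sodium iodide, [Na+].[I-] (its iodine stands only in intermediate 9)
Why: Finkelstein exchange followed by zinc insertion into the C–I bond and β-elimination (reductive opening of a 2,3-epoxy iodide) breaks only the C–O bond at the secondary carbon, so the tertiary C–O bond keeps its configuration and the vinyl handle appears.

Step 5
Reactants: 10 (3S)-3-methylpent-1-en-4-yn-3-ol; 11 4-iodophenol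
Product: 12 4-[(3S)-3-hydroxy-3-methylpent-4-en-1-yn-1-yl]phenol
Conditions: Pd(PPh3)2Cl2 (2 mol %), CuI (4 mol %), Et3N, THF, rt, degassed
Reagents that add atoms: none
Why: The Sonogashira coupling of a terminal alkyne with an aryl iodide runs at room temperature in the presence of free phenol and tertiary alcohol groups and touches no bond at the stereocentre.

**Union and endgame**

Step 6
Reactants: 12 4-[(3S)-3-hydroxy-3-methylpent-4-en-1-yn-1-yl]phenol; 5 2-[(3E)-4-iodo-3-methylbut-3-en-1-yl]-1,3,3-trimethylcyclohex-1-ene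
Product: 14 4-[(3S,6E)-3-hydroxy-3,7-dimethyl-9-(2,6,6-trimethylcyclohex-1-en-1-yl)non-6-en-1-yn-1-yl]phenol, via B-alkylborane 13 (not isolated)
Conditions: 9-BBN-H (3.3 equiv), THF, 0 °C to rt; then H2O, 5, Pd(dppf)Cl2 (5 mol %), AsPh3 (5 mol %), Cs2CO3 (4 equiv), DMF, rt to 45 °C; aq. NH4Cl
Reagents that add atoms: 9-borabicyclo[3.3.1]nonane, [BH]1C2CCCC1CCC2 (its boron and carbon atoms stand only in intermediate 13)
Why: 9-BBN-H should add anti-Markovnikov to the monosubstituted vinyl group much faster than to the hindered internal aryl alkyne (the excess covers the two O–H groups), and the B-alkyl Suzuki–Miyaura coupling with the alkenyl iodide proceeds with retention of the E geometry.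

Step 7
Reactants: 14 4-[(3S,6E)-3-hydroxy-3,7-dimethyl-9-(2,6,6-trimethylcyclohex-1-en-1-yl)non-6-en-1-yn-1-yl]phenol
Product: 15 4-[(1Z,3S,6E)-3-hydroxy-3,7-dimethyl-9-(2,6,6-trimethylcyclohex-1-en-1-yl)nona-1,6-dien-1-yl]phenol
Conditions: H2 (1 atm, stopped after one equivalent), Pd/CaCO3 poisoned with Pb(OAc)2, quinoline, EtOAc, rt
Reagents that add atoms: none
Why: The Lindlar semihydrogenation delivers hydrogen syn to the alkyne and so gives the Z alkene that the five-membered ring closure needs, while tri- and tetrasubstituted alkenes are not reduced on the poisoned catalyst.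

Step 8
Reactants: 15 4-[(1Z,3S,6E)-3-hydroxy-3,7-dimethyl-9-(2,6,6-trimethylcyclohex-1-en-1-yl)nona-1,6-dien-1-yl]phenol
Product: 16 (2S)-2-methyl-2-[(3E)-4-methyl-6-(2,6,6-trimethylcyclohex-1-en-1-yl)hex-3-en-1-yl]-1-oxaspiro[4.5]deca-3,6,9-trien-8-one
Conditions: PhI(OAc)2 (1.05 equiv), NaHCO3 (3 equiv), MeCN, −10 to 0 °C, dark
Reagents that add atoms: none
Why: Oxidative dearomatisation of a para-substituted phenol by trivalent iodine, with 5-exo capture at the ipso carbon by the tethered tertiary hydroxyl that the Z alkene holds in reach, is the known spiroetherification to 1-oxaspiro[4.5]decadienones; the spiro carbon carries two identical dienone arms and is no stereocentre, and C2 keeps its C–O bond.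

Step 9
Reactants: 16 (2S)-2-methyl-2-[(3E)-4-methyl-6-(2,6,6-trimethylcyclohex-1-en-1-yl)hex-3-en-1-yl]-1-oxaspiro[4.5]deca-3,6,9-trien-8-one
Product: 17 (2S)-2-methyl-2-[(3E)-4-methyl-6-(2,6,6-trimethylcyclohex-1-en-1-yl)hex-3-en-1-yl]-2H-chromen-6-ol (CNP0157994.1)
Conditions: BF3·OEt2 (0.2 equiv), 2,6-di-tert-butylpyridine (0.2 equiv), CH2Cl2, −78 to −40 °C, dark; Et3N quench
Reagents that add atoms: none
Why: BF3 binds the dienone oxygen and places positive charge on the carbon next to the spiro centre, alkenyl carbon C4 then moves by a suprafacial 1,2-shift from the spiro carbon to that carbon, the cation left behind is held by the lone pair of O1, and loss of the proton from C4a gives the arene. The closest known reaction type is the dienone–phenol rearrangement of spiro[4.5]decadienones and of para-quinol ethers, including the alkenyl shift that turns 1-oxaspiro[4.5]trienone lactones into coumarins. The six-membered ring is not closed by a cyclisation: the dihydrofuran ring O1–C2–C3=C4–C(spiro) takes in one dienone carbon through a three-centre transition state and so grows from five to six members. No stereocentre is formed, and C2 is retained because none of its four bonds takes part. The step needs carbon and not oxygen to migrate (an oxygen shift would give the 7-hydroxy isomer), which the oxocarbenium stabilisation by O1 and the high migratory aptitude of an sp2 carbon should secure, and the two dienone carbons that flank the spiro centre lead to the same product. It also needs the allylic C2–O1 bond and the side-chain alkenes to stay untouched, which the preferred binding of BF3 to the more basic carbonyl oxygen, the low temperature, the hindered pyridine as proton buffer and the gain of aromaticity should secure.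

**Compound list**

1 | dihydro-β-ionone, 4-(2,6,6-trimethylcyclohex-1-en-1-yl)butan-2-one | CC(=O)CCC1=C(C)CCCC1(C)C | starting material
2 | diethyl 4-(2,6,6-trimethylcyclohex-1-en-1-yl)but-1-en-2-yl phosphate | C=C(CCC1=C(C)CCCC1(C)C)OP(=O)(OCC)OCC | intermediate
3 | 2-(but-3-yn-1-yl)-1,3,3-trimethylcyclohex-1-ene | C#CCCC1=C(C)CCCC1(C)C | intermediate
4 | dimethyl[(1E)-2-methyl-4-(2,6,6-trimethylcyclohex-1-en-1-yl)but-1-en-1-yl]alane | CC1=C(CC/C(C)=C/[Al](C)C)C(C)(C)CCC1 | intermediate
5 | 2-[(3E)-4-iodo-3-methylbut-3-en-1-yl]-1,3,3-trimethylcyclohex-1-ene | CC1=C(CC/C(C)=C/I)C(C)(C)CCC1 | intermediate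
6 | (E)-3-methylpent-2-en-4-yn-1-ol | C#C/C(C)=C/CO | starting material
7 | [(2R,3R)-3-ethynyl-3-methyloxiran-2-yl]methanol | OC[C@H]1O[C@]1(C)C#C | intermediate
8 | [(2R,3R)-3-ethynyl-3-methyloxiran-2-yl]methyl 4-toluenesulfonate | Cc1ccc(cc1)S(=O)(=O)OC[C@H]1O[C@]1(C)C#C | intermediate
9 | (2R,3S)-2-ethynyl-3-(iodomethyl)-2-methyloxirane | IC[C@H]1O[C@]1(C)C#C | intermediate
10 | (3S)-3-methylpent-1-en-4-yn-3-ol | C=C[C@@](O)(C)C#C | intermediate
11 | 4-iodophenol | Oc1ccc(I)cc1 | starting material
12 | 4-[(3S)-3-hydroxy-3-methylpent-4-en-1-yn-1-yl]phenol | C=C[C@@](O)(C)C#Cc1ccc(O)cc1 | intermediate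
13 | 4-[(3S)-5-(9-borabicyclo[3.3.1]nonan-9-yl)-3-hydroxy-3-methylpent-1-yn-1-yl]phenol (drawn with free O–H groups, which are held as borinates until water is added) | B1(C2CCCC1CCC2)CC[C@@](O)(C)C#Cc1ccc(O)cc1 | intermediate
14 | 4-[(3S,6E)-3-hydroxy-3,7-dimethyl-9-(2,6,6-trimethylcyclohex-1-en-1-yl)non-6-en-1-yn-1-yl]phenol | CC1=C(CC/C(C)=C/CC[C@@](O)(C)C#Cc2ccc(O)cc2)C(C)(C)CCC1 | intermediate
15 | 4-[(1Z,3S,6E)-3-hydroxy-3,7-dimethyl-9-(2,6,6-trimethylcyclohex-1-en-1-yl)nona-1,6-dien-1-yl]phenol | CC1=C(CC/C(C)=C/CC[C@@](O)(C)/C=C\c2ccc(O)cc2)C(C)(C)CCC1 | intermediate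
16 | (2S)-2-methyl-2-[(3E)-4-methyl-6-(2,6,6-trimethylcyclohex-1-en-1-yl)hex-3-en-1-yl]-1-oxaspiro[4.5]deca-3,6,9-trien-8-one | CC1=C(CC/C(C)=C/CC[C@@]2(C)C=CC3(O2)C=CC(=O)C=C3)C(C)(C)CCC1 | intermediate
17 | (2S)-2-methyl-2-[(3E)-4-methyl-6-(2,6,6-trimethylcyclohex-1-en-1-yl)hex-3-en-1-yl]-2H-chromen-6-ol | CC1=C(CC/C(C)=C/CC[C@@]2(C)C=Cc3cc(O)ccc3O2)C(C)(C)CCC1 | target

**Step count and risks**

Total step count: 9. Longest linear sequence: 7 steps (steps 3 to 9, from 6 to 17). Fragment A (steps 1 and 2) joins in step 6.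

**Step 9 (key step).**
- What may go wrong: ionisation of the allylic C2–O1 bond, with loss of configuration, may outrun the 1,2-shift.
- The fallback sets out from 14 and comes back at 17. It keeps the ring enlargement but runs it on a saturated tether and adds the C3=C4 unsaturation afterwards.
- Hydrogenation of the alkyne of 14 with H2 and RhCl(PPh3)3 in benzene–ethanol leaves tri- and tetrasubstituted alkenes alone. It should give the saturated hydroxyalkylphenol F1.
- PhI(OAc)2 in MeCN should close F1 to the saturated spirodienone F2, whose C2–O1 bond is no longer allylic.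
- BF3·OEt2 at −20 to 0 °C should then shift the sp3 carbon C4 and give the chromanol F3.
- Dehydrogenation of the 6-hydroxychroman with DDQ in toluene should give 17.

**Step 8.**
- What may go wrong: the oxidant or the dearomatised cation may attack the electron-rich side-chain alkenes, in competition with capture by the tertiary hydroxyl.
- The fallback sets out from 12 and comes back at 17. It moves the fragment union to the end, so the polyene chain never meets the oxidant or the Lewis acid.
- Lindlar semihydrogenation of 12, watched closely because of the vinyl group, should give the Z-dienol F4.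
- PhI(OAc)2 with NaHCO3 should give the vinyl spirotrienone F5.
- BF3·OEt2 at −78 °C should give the vinylchromenol F6 by the same ring enlargement.
- 9-BBN-H should add to the terminal vinyl group in preference to the cyclic styrene-type alkene and give the chromenyl borane F7.
- F7 is coupled with 5 under Pd(dppf)Cl2 and Cs2CO3 to give 17.

**Step 6.**
- What may go wrong: the excess borane that the two O–H groups demand may hydroborate the aryl alkyne, or the borane may be lost by protodeboronation before coupling.
- The fallback sets out from 10 and comes back at 14. It reverses the order of the two couplings, so neither the acidic phenol nor the aryl-conjugated alkyne is present during hydroboration.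
- EtMgBr (2.2 equiv), Me3SiCl and a mild acidic work-up should give the C-silylated enynol F8.
- 9-BBN-H should give the silylalkynyl borane F9, with the alkyne shielded by silicon.
- Suzuki–Miyaura coupling with 5 should give the silylated chain alkynol F10.
- K2CO3 in MeOH should free the terminal chain alkynol F11.
- Sonogashira coupling of F11 with 11 gives 14.

**Further compounds**

F1 | step 9 | 4-[(3S,6E)-3-hydroxy-3,7-dimethyl-9-(2,6,6-trimethylcyclohex-1-en-1-yl)non-6-en-1-yl]phenol | CC1=C(CC/C(C)=C/CC[C@@](O)(C)CCc2ccc(O)cc2)C(C)(C)CCC1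
F2 | step 9 | (2S)-2-methyl-2-[(3E)-4-methyl-6-(2,6,6-trimethylcyclohex-1-en-1-yl)hex-3-en-1-yl]-1-oxaspiro[4.5]deca-6,9-dien-8-one | CC1=C(CC/C(C)=C/CC[C@@]2(C)CCC3(O2)C=CC(=O)C=C3)C(C)(C)CCC1
F3 | step 9 | (2S)-2-methyl-2-[(3E)-4-methyl-6-(2,6,6-trimethylcyclohex-1-en-1-yl)hex-3-en-1-yl]chroman-6-ol | CC1=C(CC/C(C)=C/CC[C@@]2(C)CCc3cc(O)ccc3O2)C(C)(C)CCC1
F4 | step 8 | 4-[(1Z,3S)-3-hydroxy-3-methylpenta-1,4-dien-1-yl]phenol | C=C[C@@](O)(C)/C=C\c1ccc(O)cc1
F5 | step 8 | (2S)-2-ethenyl-2-methyl-1-oxaspiro[4.5]deca-3,6,9-trien-8-one | C=C[C@@]1(C)C=CC2(O1)C=CC(=O)C=C2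
F6 | step 8 | (2S)-2-ethenyl-2-methyl-2H-chromen-6-ol | C=C[C@@]1(C)C=Cc2cc(O)ccc2O1
F7 | step 8 | (2S)-2-[2-(9-borabicyclo[3.3.1]nonan-9-yl)ethyl]-2-methyl-2H-chromen-6-ol | B1(C2CCCC1CCC2)CC[C@@]1(C)C=Cc2cc(O)ccc2O1
F8 | step 6 | (3S)-3-methyl-5-(trimethylsilyl)pent-1-en-4-yn-3-ol | C=C[C@@](O)(C)C#C[Si](C)(C)C
F9 | step 6 | (3S)-5-(9-borabicyclo[3.3.1]nonan-9-yl)-3-methyl-1-(trimethylsilyl)pent-1-yn-3-ol | B1(C2CCCC1CCC2)CC[C@@](O)(C)C#C[Si](C)(C)C
F10 | step 6 | (3S,6E)-3,7-dimethyl-1-(trimethylsilyl)-9-(2,6,6-trimethylcyclohex-1-en-1-yl)non-6-en-1-yn-3-ol | CC1=C(CC/C(C)=C/CC[C@@](O)(C)C#C[Si](C)(C)C)C(C)(C)CCC1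
F11 | step 6 | (3S,6E)-3,7-dimethyl-9-(2,6,6-trimethylcyclohex-1-en-1-yl)non-6-en-1-yn-3-ol | CC1=C(CC/C(C)=C/CC[C@@](O)(C)C#C)C(C)(C)CCC1
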